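**Strategy.** The benzo ring of the target carries bromine at C5 and C6, so cleaving the pyrrole ring at N1–C7a and C3–C3a leaves an aryne (C3a≡C7a) with a mirror plane through the C5–C6 bond: whichever aryne carbon takes nitrogen, the same 5,6-dibromo pattern results. One fluoride-triggered operation joins this 4,5-dibromobenzyne to an N-Boc dehydroalanine ester, forming both bonds and the five-membered ring. The aryne comes from an ortho-silyl aryl triflate made from 3,4-dibromophenol. The C2 carboxyl group that activates the alkene is afterwards expelled as CO2 in the aromatising step, which also installs the C3 bromine.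

Key step: step 4

Remark: the target has no stereocentre and is achiral, so there is no enantiomer to select; the only stereocentre on the route (C2 of the indoline) is formed racemic and is destroyed on aromatisation.

**Step 1**
Reactants: 1 3,4-dibromophenol
Product: 2 4,5-dibromo-2-iodophenol
Conditions: NIS (1.0 equiv), TsOH·H2O (cat.), MeCN, 0 °C → rt
Reagents that add atoms: N-iodosuccinimide, O=C1CCC(=O)N1I
Why: Electrophilic aromatic iodination ortho to the phenol OH (the para position carries bromine); of the two ortho carbons the one between OH and Br is shielded, so iodine should enter at C6 of 1, and one equivalent of NIS limits di-iodination.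

**Step 2**
Reactants: 2 4,5-dibromo-2-iodophenol
Product: 3 (4,5-dibromo-2-iodophenoxy)trimethylsilane
Conditions: HMDS (0.6 equiv), THF, 65 °C; concentrate and use crude
Reagents that add atoms: hexamethyldisilazane, C[Si](C)(C)N[Si](C)(C)C
Why: O-silylation of the phenol with HMDS releases only ammonia, so the moisture-sensitive aryl silyl ether can be taken on after simple evaporation.

**Step 3**
Reactants: 3 (4,5-dibromo-2-iodophenoxy)trimethylsilane
Product: 6 4,5-dibromo-2-(trimethylsilyl)phenyl trifluoromethanesulfonate, via aryllithium 4 (not isolated), via lithium 2-silylphenolate 5 (not isolated)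
Conditions: n-BuLi (1.0 equiv), THF, −100 °C then −78 °C; Tf2O, −100 °C → rt
Reagents that add atoms: trifluoromethanesulfonic anhydride, O=S(=O)(OS(=O)(=O)C(F)(F)F)C(F)(F)F
Why: Iodine–lithium exchange is much faster than bromine–lithium exchange at −100 °C, the ortho-lithiated silyl ether 4 then undergoes the anionic 1,3 O→C silyl shift (retro-Brook rearrangement) to phenolate 5, and O-triflation completes the standard one-pot construction of an ortho-silylaryl triflate.

**Step 4**
Reactants: 6 4,5-dibromo-2-(trimethylsilyl)phenyl trifluoromethanesulfonate; 7 methyl 2-[(tert-butoxycarbonyl)amino]acrylate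
Product: 9 methyl (±)-1-(tert-butoxycarbonyl)-5,6-dibromoindoline-2-carboxylate, via 4,5-dibromobenzyne 8 (not isolated)
Conditions: TBAT (1.5 equiv), THF, 23 °C; 6 added slowly to 7 (1.5 equiv)
Reagents that add atoms: none
Why: Fluoride from TBAT attacks silicon in 6 and triflate leaves, giving 4,5-dibromobenzyne 8; the carbamate nitrogen of 7 adds to one aryne carbon (N1–C7a) and the aryl anion so formed adds to the CH2 terminus of the acrylate (C3–C3a), after which the ester enolate is protonated. This is the known fluoride-induced formal [3+2] annulation of arynes with N-carbamoyl dehydroamino esters (aryne amination followed by intramolecular Michael addition), applied here to a dibromoaryne. The five-membered ring closes in a 5-endo-trig mode, feasible because the anion is generated in the ring plane next to the ester-activated alkene and has no other fast outlet. The only new stereocentre, C2, comes from unselective protonation of the enolate, so 9 is racemic, which is harmless because C2 becomes sp2 in step 6. No regiochemical control is needed, since the mirror plane of 8 through the midpoints of the triple bond and the C4–C5 bond makes both orientations of addition give the same 5,6-dibromo product. The selectivity that is needed, ring closure ahead of protonation of the aryl anion or attack through carbon, is secured by the carbamate (not amide) nitrogen and the geminal ester, and the bromines, being meta and para to the anionic carbon, cannot be lost by elimination.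

**Step 5**
Reactants: 9 methyl (±)-1-(tert-butoxycarbonyl)-5,6-dibromoindoline-2-carboxylate
Product: 11 (±)-5,6-dibromoindoline-2-carboxylic acid, via amino ester 10 (not isolated)
Conditions: 6 M aq. HCl, 1,4-dioxane, 90 °C; concentrate, isolate at pH 3–4
Reagents that add atoms: water, O
Why: Acidolysis of the tert-butyl carbamate (loss of isobutene, then decarboxylation of the carbamic acid) gives amino ester 10, whose acid-catalysed ester hydrolysis follows in the same pot; aryl bromides and the indoline ring are inert to hot aqueous acid.

**Step 6**
Reactants: 11 (±)-5,6-dibromoindoline-2-carboxylic acid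
Product: 14 3,5,6-tribromo-1H-indole, via N-bromo amino acid 12 (not isolated), via 5,6-dibromo-1H-indole 13 (not isolated)
Conditions: NBS (2.05 equiv, portionwise), NaHCO3, DMF, 0 °C → rt, dark
Reagents that add atoms: N-bromosuccinimide, O=C1CCC(=O)N1Br
Why: Halogenative oxidative decarboxylation of an α-amino acid, in which NBS brominates the indoline nitrogen (the N-halogenation also used to dehydrogenate indolines), the carboxylate of 12 fragments with loss of CO2 and bromide to the 3H tautomer of 13, and the second equivalent brominates the most nucleophilic indole carbon C3 by electrophilic substitution, so any early C3 bromination is productive.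

**Compound list**
1 | 3,4-dibromophenol | Oc1ccc(Br)c(Br)c1 | starting material
2 | 4,5-dibromo-2-iodophenol | Oc1cc(Br)c(Br)cc1I | intermediate
3 | (4,5-dibromo-2-iodophenoxy)trimethylsilane | C[Si](C)(C)Oc1cc(Br)c(Br)cc1I | intermediate
4 | [4,5-dibromo-2-(trimethylsilyloxy)phenyl]lithium | [Li]c1cc(Br)c(Br)cc1O[Si](C)(C)C | intermediate
5 | lithium 4,5-dibromo-2-(trimethylsilyl)phenolate | [Li+].[O-]c1cc(Br)c(Br)cc1[Si](C)(C)C | intermediate
6 | 4,5-dibromo-2-(trimethylsilyl)phenyl trifluoromethanesulfonate | C[Si](C)(C)c1cc(Br)c(Br)cc1OS(=O)(=O)C(F)(F)F | intermediate
7 | methyl 2-[(tert-butoxycarbonyl)amino]acrylate | C=C(NC(=O)OC(C)(C)C)C(=O)OC | starting material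
8 | 4,5-dibromobenzyne | BrC1=CC#CC=C1Br | intermediate
9 | methyl (±)-1-(tert-butoxycarbonyl)-5,6-dibromoindoline-2-carboxylate | COC(=O)C1Cc2cc(Br)c(Br)cc2N1C(=O)OC(C)(C)C | intermediate
10 | methyl (±)-5,6-dibromoindoline-2-carboxylate | COC(=O)C1Cc2cc(Br)c(Br)cc2N1 | intermediate
11 | (±)-5,6-dibromoindoline-2-carboxylic acid | OC(=O)C1Cc2cc(Br)c(Br)cc2N1 | intermediate
12 | (±)-1,5,6-tribromoindoline-2-carboxylic acid | OC(=O)C1Cc2cc(Br)c(Br)cc2N1Br | intermediate
13 | 5,6-dibromo-1H-indole | Brc1cc2cc[nH]c2cc1Br | intermediate
14 | 3,5,6-tribromo-1H-indole | Brc1cc2[nH]cc(Br)c2cc1Br | target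

**Total step count:** 6
**Longest linear sequence:** 6 steps (1 → 2 → 3 → 6 → 9 → 11 → 14); 7 is bought and enters at step 4.

**Steps most likely to fail**

Step 4. The aryl anion may be protonated before it closes the ring, or the aryne may be consumed by self-reaction or by fluoride, so that only N-arylation or no union at all results. The fallback sets out from 7 and comes back at 13, replacing the symmetry argument by a regiodefined aryl iodide. Commercial 3,4-dibromoaniline is iodinated with NIS in MeCN at its open ortho position to give 4,5-dibromo-2-iodoaniline F1. A ligand-free Heck coupling (Pd(OAc)2, Bu4NCl, NaHCO3, DMF, 80 °C), selective for C–I over C–Br, joins F1 to 7 and gives methyl (Z)-3-(2-amino-4,5-dibromophenyl)-2-[(tert-butoxycarbonyl)amino]prop-2-enoate F2. TsOH in warm toluene lets the aniline nitrogen add to the enamide α-carbon and expel tert-butyl carbamate, giving methyl 5,6-dibromo-1H-indole-2-carboxylate F3. NaOH in aqueous methanol gives 5,6-dibromo-1H-indole-2-carboxylic acid F4, and copper in hot quinoline removes CO2 to give 13. One equivalent of NBS in DMF then converts 13 to 14 as in the second stage of step 6.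

Step 6. Bromination of the benzo ring at C7 may precede N-bromination, the N-bromo intermediate may lose HBr without losing CO2, or the product may be brominated further at C2. The fallback sets out from 9 and comes back at 13, moving the decarboxylation to the carbamate stage so that no free aniline nitrogen meets an electrophilic halogen. LiOH in aqueous THF gives 1-(tert-butoxycarbonyl)-5,6-dibromoindoline-2-carboxylic acid F5. Anodic decarboxylative methoxylation (non-Kolbe electrolysis, graphite electrodes, MeOH, catalytic NaOMe) proceeds through the N-acyliminium ion and gives tert-butyl 5,6-dibromo-2-methoxyindoline-1-carboxylate F6. Catalytic TsOH in warm toluene eliminates methanol to give tert-butyl 5,6-dibromo-1H-indole-1-carboxylate F7, and K2CO3 in methanol removes the indole N-Boc group to give 13. A single, separately dosed equivalent of NBS in DMF at 0 °C then gives 14.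

Step 3. Exchange at one of the vicinal bromines may compete with exchange at iodine and lead to loss of lithium bromide and aryne-derived tars, or the silyl shift may be incomplete before triflation. The fallback sets out from 2 and comes back at 6, replacing lithium by magnesium. Phenol 2 is deprotonated with MeMgCl and treated with i-PrMgCl·LiCl (THF, −20 °C), which exchanges aryl iodides and leaves aryl bromides alone. Quenching with excess TMSCl gives [4,5-dibromo-2-(trimethylsilyloxy)phenyl]trimethylsilane F8, whose O–Si bond is cleaved on aqueous NH4Cl work-up to give 4,5-dibromo-2-(trimethylsilyl)phenol F9. Tf2O and pyridine in CH2Cl2 at 0 °C then give 6.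

**Further compounds**
F1 | step 4 | 4,5-dibromo-2-iodoaniline | Nc1cc(Br)c(Br)cc1I
F2 | step 4 | methyl (Z)-3-(2-amino-4,5-dibromophenyl)-2-[(tert-butoxycarbonyl)amino]prop-2-enoate | COC(=O)/C(NC(=O)OC(C)(C)C)=C/c1cc(Br)c(Br)cc1N
F3 | step 4 | methyl 5,6-dibromo-1H-indole-2-carboxylate | COC(=O)c1cc2cc(Br)c(Br)cc2[nH]1
F4 | step 4 | 5,6-dibromo-1H-indole-2-carboxylic acid | OC(=O)c1cc2cc(Br)c(Br)cc2[nH]1
F5 | step 6 | (±)-1-(tert-butoxycarbonyl)-5,6-dibromoindoline-2-carboxylic acid | OC(=O)C1Cc2cc(Br)c(Br)cc2N1C(=O)OC(C)(C)C
F6 | step 6 | tert-butyl (±)-5,6-dibromo-2-methoxyindoline-1-carboxylate | COC1Cc2cc(Br)c(Br)cc2N1C(=O)OC(C)(C)C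
F7 | step 6 | tert-butyl 5,6-dibromo-1H-indole-1-carboxylate | CC(C)(C)OC(=O)n1ccc2cc(Br)c(Br)cc21
F8 | step 3 | [4,5-dibromo-2-(trimethylsilyloxy)phenyl]trimethylsilane | C[Si](C)(C)Oc1cc(Br)c(Br)cc1[Si](C)(C)C
F9 | step 3 | 4,5-dibromo-2-(trimethylsilyl)phenol | Oc1cc(Br)c(Br)cc1[Si](C)(C)C
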